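The seven-membered carbocycle is disconnected at C1–C10 and C8–C9. The feature exploited is that the tertiary carbinol C1 and the only ring CH2, C8, are the two termini of a severed ether bridge, while the trans C9-carbinol/C10-methyl pair maps onto an (E)-propenyl silyl ether. One oxidopyrylium (5+2) cycloaddition therefore forms both bonds, closes the cycloheptene and the 8-oxabicyclo[3.2.1]octenone, and sets C1, C8, C9 and C10. Its precursor is a 2-(alkoxymethyl)-3-oxidopyrylium (C1, C5–C8 and the C1 oxygen), released from an aroyloxypyranone made by Achmatowicz rearrangement. Reductive scission of C8–O then gives a cycloheptenone on which the lactone, the ester and the crotonoyl group are installed.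

Key step: step 5

Numbering and faces: cycloheptane C1 (tertiary carbinol), C5 (ester carbon), C6 (lactone O–CH), C7 (lactone CH), C8 (CH2), C9 (CHOH), C10 (CHCH3); C2–C4 are the crotonoyl carbons and C11–C13 the lactone carbons (C13 = exocyclic CH2). α is the face of the C1 oxygen (the former bridge side), β the opposite face.

Structure check: with the bridge oxygen α, the cycloadduct needed is the (1R,5S,6S,7S) isomer, silyloxy β (endo, anti to the bridge) and methyl α (exo). This maps onto C9 β-OH and C10 α-CH3 of the target, so the target structure needs no correction.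

Assumption: the sense of induction of the aminothiourea is not predicted, so the catalyst antipode that gives the (1R,5S,6S,7S) cycloadduct is chosen in a first run; 2-[(4-methoxybenzyl)oxy]acetaldehyde is taken as a catalogue compound.

Step 1
Reactants: 1 furan; 2 2-[(4-methoxybenzyl)oxy]acetaldehyde
Product: 4 1-(furan-2-yl)-2-[(4-methoxybenzyl)oxy]ethan-1-ol (racemic), via 2-furyllithium 3 (not isolated)
Conditions: n-BuLi, THF, −78 → 0 °C; then 2, −78 °C; aq. NH4Cl
Reagents that add atoms: none
Why: C2-lithiation of furan and 1,2-addition to the aldehyde give the furyl carbinol needed for the Achmatowicz rearrangement; its stereocentre is erased when the pyrylium forms, so no control is required.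

Step 2
Reactants: 4 furyl carbinol
Product: 6 6-hydroxy-2-{[(4-methoxybenzyl)oxy]methyl}-2H-pyran-3(6H)-one, via hydroxy keto enal 5 (not isolated)
Conditions: NBS, NaHCO3, NaOAc, THF–H2O (4:1), 0 °C
Reagents that add atoms: water, O
Why: Achmatowicz rearrangement, in which bromonium-induced oxidative opening of the furan gives the (Z)-ene-dicarbonyl compound and the carbinol oxygen closes onto the aldehyde, the buffered medium sparing the p-methoxybenzyl ether.

Step 3
Reactants: 6 pyranone lactol
Product: 7 5-oxo-6-{[(4-methoxybenzyl)oxy]methyl}-5,6-dihydro-2H-pyran-2-yl 3,4,5-trifluorobenzoate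
Conditions: 3,4,5-trifluorobenzoyl chloride, pyridine, DMAP (cat.), CH2Cl2, −20 → 0 °C
Reagents that add atoms: 3,4,5-trifluorobenzoyl chloride, O=C(Cl)c1cc(F)c(F)c(F)c1
Why: acylation of the lactol installs an electron-poor aroate, a leaving group that a thiourea can bind and that departs under the mild conditions of step 5, both anomers converging on the same ylide.

Step 4
Reactants: 8 allyloxy(tert-butyl)dimethylsilane
Product: 9 (E)-tert-butyldimethyl(prop-1-en-1-yloxy)silane
Conditions: [Ir(cod)(PPh2Me)2]PF6 (0.5 mol %, activated with H2, then degassed), THF, rt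
Reagents that add atoms: none
Why: allyl-ether isomerisation by the cationic iridium hydride, a 1,3-hydrogen shift known to favour the (E)-propenyl ether strongly; this geometry later becomes the trans C9/C10 relationship.

Step 5
Reactants: 7 aroyloxypyranone; 9 (E)-propenyl silyl ether
Product: 11 (1R,5S,6S,7S)-6-[(tert-butyldimethylsilyl)oxy]-1-{[(4-methoxybenzyl)oxy]methyl}-7-methyl-8-oxabicyclo[3.2.1]oct-3-en-2-one, via 3-oxidopyrylium 10 (not isolated)
Conditions: 1-[(1R,2R)-2-amino-1,2-diphenylethyl]-3-[3,5-bis(trifluoromethyl)phenyl]thiourea or its antipode (15 mol %), 1,3-bis[3,5-bis(trifluoromethyl)phenyl]thiourea (15 mol %), AcOH (15 mol %), 9 (4 equiv), toluene, rt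
Reagents that add atoms: none
Why: Loss of the aroate from 7 (thiourea-assisted, the ketone being carried as its condensate with the primary amine of the catalyst) unveils the pyrylium ylide 10, whose two carbons flanking the ring oxygen add suprafacially across the enol ether in a concerted but asynchronous six-electron (5+2) cycloaddition, the closest known reaction type being the aminothiourea-catalysed intermolecular oxidopyrylium cycloaddition with vinyl ethers. The cycloheptene ring closes by intermolecular union of the five-carbon ylide with the two-carbon alkene (C8–C9 and C1–C10 formed in the same event), and the oxygen bridge with its tetrahydrofuran ring closes as a consequence, because the pyrylium oxygen already links C1 and C8. C9 and C10 should come out trans because the (E)-geometry of 9 is conserved, the silyloxy group should sit endo (anti to the bridge, under the enone) through the usual secondary overlap of an alkoxy substituent so that the methyl is exo, and C1 and C8 are fixed relative to these by the bridge. Absolute configuration rests on the chiral aminothiourea, which holds the aroate and shields one face of the bound pyrylium. The step needs the nucleophilic β-carbon of the enol ether (C10) to bond to the ylide carbon next to the oxido-bearing carbon (C1), where the ylide has its largest frontier coefficient, and the oxygen-bearing carbon (C9) to close onto C8, which is the orientation generally found with vinyl ethers. It also needs endo selectivity and a geometrically pure enol ether, the latter secured in step 4.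

Step 6
Reactants: 11 cycloadduct
Product: 13 7-hydroxy-7-{[(4-methoxybenzyl)oxy]methyl}-6-methyl-5-[(tert-butyldimethylsilyl)oxy]cyclohept-2-en-1-one (1α-OH; 9β-OSi; 10α-CH3), via deconjugated cyclohept-3-enone 12 (not isolated)
Conditions: SmI2 (2.5 equiv), THF–MeOH, −78 °C; work-up; then DBU (10 mol %), CH2Cl2, 0 °C
Reagents that add atoms: none
Why: vinylogous reductive elimination, in which two-electron reduction of the enone puts the carbanion (organosamarium) character at C7, β to the C8–O bond, so the bridge is expelled at C8 as the tertiary C1 alkoxide and the extended dienolate is protonated at C6 and then moved into conjugation by the amidine base, C1, C9 and C10 being untouched.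

Step 7
Reactants: 13 α-hydroxy enone
Product: 14 7-{[(4-methoxybenzyl)oxy]methyl}-6-methyl-5-[(tert-butyldimethylsilyl)oxy]-7-[(triethylsilyl)oxy]cyclohept-2-en-1-one
Conditions: Et3SiOTf, 2,6-lutidine, CH2Cl2, −78 → −20 °C
Reagents that add atoms: triethylsilyl trifluoromethanesulfonate, CC[Si](CC)(CC)OS(=O)(=O)C(F)(F)F
Why: silyl triflate silylation of the tertiary α-ketol hydroxyl, so that the C1 oxygen can neither chelate in the reduction nor direct the later epoxidation to the α-face.

Step 8
Reactants: 14 silylated enone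
Product: 15 7-{[(4-methoxybenzyl)oxy]methyl}-6-methyl-5-[(tert-butyldimethylsilyl)oxy]-7-[(triethylsilyl)oxy]cyclohept-2-en-1-ol (C5 α-OH)
Conditions: i-Bu2AlH, toluene, −78 °C; aq. KNaC4H4O6 (potassium sodium tartrate)
Reagents that add atoms: none
Why: 1,2-reduction under non-chelating conditions, where the C1 silyloxy group lies perpendicular to the carbonyl plane (polar Felkin–Anh arrangement) and the aluminium hydride attacks C5 from the β-face, anti to the C1–O bond, which should set the C5 hydroxyl α as the sigmatropic transfer to the α-face of C7 requires.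

Step 9
Reactants: 15 allylic alcohol; 16 acetic anhydride
Product: 17 acetate of 15
Conditions: pyridine, DMAP (cat.), CH2Cl2, rt
Reagents that add atoms: none
Why: DMAP-catalysed acylation of the only free hydroxyl, the acetate supplying C11 and C12.

Step 10
Reactants: 17 allylic acetate
Product: 20 2-[4-{[(4-methoxybenzyl)oxy]methyl}-5-methyl-6-[(tert-butyldimethylsilyl)oxy]-4-[(triethylsilyl)oxy]cyclohept-2-en-1-yl]acetic acid (C7 α-CH2CO2H), via silyl ketene acetal 18 (not isolated), via trimethylsilyl ester 19 (not isolated)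
Conditions: LiN(i-Pr)2, Me3SiCl, THF, −78 °C → rt, then 50 °C; aq. citric acid
Reagents that add atoms: none
Why: Ireland–Claisen rearrangement, in which the O-silyl ketene acetal rearranges suprafacially across the C5–C6–C7 allyl unit, so the C7–C11 bond forms on the α-face from which the C5–O bond departs and the double bond moves to C5=C6.

Step 11
Reactants: 20 unsaturated acid
Product: 21 2-[4-(hydroxymethyl)-5-methyl-6-[(tert-butyldimethylsilyl)oxy]-4-[(triethylsilyl)oxy]cyclohept-2-en-1-yl]acetic acid
Conditions: DDQ, CH2Cl2–pH 7 phosphate buffer, 0 °C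
Reagents that add atoms: none
Why: oxidative removal of the p-methoxybenzyl ether by benzylic hydride abstraction in buffered wet solvent, which leaves both silyl ethers, the acid and the alkene intact and frees the β-face hydroxymethyl group as a directing group.

Step 12
Reactants: 21 hydroxy acid
Product: 23 8-hydroxy-7-(hydroxymethyl)-6-methyl-5-[(tert-butyldimethylsilyl)oxy]-7-[(triethylsilyl)oxy]octahydro-2H-cyclohepta[b]furan-2-one (cis-fused; C5 β-OH), via epoxy acid 22 (not isolated)
Conditions: VO(acac)2 (5 mol %), t-BuOOH, CH2Cl2, 0 °C → rt; then PPTS (cat.)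
Reagents that add atoms: tert-butyl hydroperoxide, CC(C)(C)OO
Why: hydroxyl-directed epoxidation through the vanadium alkoxide of the homoallylic CH2OH (the allylic C1 oxygen being silylated) delivers oxygen to the β-face of C5=C6, and the α-face carboxylic acid then opens the epoxide at C6 in a 5-exo anti fashion, which sets C6–O α (cis-fused γ-lactone) and C5–OH β in one operation.

Step 13
Reactants: 23 hydroxy lactone; 24 N,N-dimethylmethyleneiminium iodide
Product: 27 3-methylidene analogue of 23, via Mannich base 25 (not isolated), via trimethylammonium iodide 26 (not isolated)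
Conditions: LiN(i-Pr)2 (3.3 equiv), THF, −78 °C; 24, −78 → 0 °C; work-up; then MeI, MeOH, rt; aq. NaHCO3
Reagents that add atoms: none
Why: α-methylenation by Mannich reaction of the lactone lithium enolate (the two hydroxyls carried as alkoxides), exhaustive N-methylation and base-induced β-elimination of trimethylamine, which creates C13 and removes the C11 stereocentre.

Step 14
Reactants: 27 methylene lactone diol
Product: 28 7-carbaldehyde (C1–CHO) derived from 27
Conditions: TEMPO (cat.), PhI(OAc)2, CH2Cl2, rt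
Reagents that add atoms: none
Why: oxoammonium oxidation, selective for the primary alcohol over the hindered secondary C5 hydroxyl and harmless to the methylene lactone; the aldehyde has no α-hydrogen and cannot epimerise.

Step 15
Reactants: 28 hydroxy aldehyde; 29 isovaleryl chloride
Product: 30 C5 3-methylbutanoate of 28
Conditions: pyridine, DMAP (cat.), CH2Cl2, 0 °C → rt
Reagents that add atoms: none
Why: pyridine/DMAP acylation of the C5 β-hydroxyl, now the only free hydroxyl, with retention at C5.

Step 16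
Reactants: 30 ester aldehyde; 31 (E)-1-bromoprop-1-ene
Product: 33 (E)-1-hydroxybut-2-enyl compound (C2 epimers), via propenylchromium dichloride 32 (not isolated)
Conditions: CrCl2, NiCl2 (cat.), DMF, rt
Reagents that add atoms: none
Why: Nozaki–Hiyama–Kishi addition, in which the alkenylchromium reagent adds to the aldehyde only, tolerating the ester, the methylene lactone and both silyl ethers, and keeps the (E)-geometry; the C2 carbinol mixture is erased in the next step.

Step 17
Reactants: 33 allylic alcohol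
Product: 34 bis-silyl ether of the target
Conditions: Dess–Martin periodinane, CH2Cl2, 0 °C → rt
Reagents that add atoms: none
Why: Dess–Martin oxidation of the allylic alcohol, the only free hydroxyl, to the (E)-enone.

Step 18
Reactants: 34 bis-silyl ether
Product: 35 target compound
Conditions: HF·pyridine, THF–pyridine, 0 °C → rt
Reagents that add atoms: none
Why: fluoride-assisted cleavage of the tertiary triethylsilyl and secondary tert-butyldimethylsilyl ethers under buffered acidic conditions that the enone, the methylene lactone and the ester tolerate, which releases the C1 and C9 hydroxyls.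

Compound list
1 | furan | c1ccoc1 | starting material
2 | 2-[(4-methoxybenzyl)oxy]acetaldehyde | O=CCOCc1ccc(OC)cc1 | starting material
3 | 2-furyllithium | [Li]c1ccco1 | intermediate (not isolated)
4 | 1-(furan-2-yl)-2-[(4-methoxybenzyl)oxy]ethan-1-ol (racemic) | OC(COCc1ccc(OC)cc1)c1ccco1 | intermediate
5 | (Z)-5-hydroxy-6-[(4-methoxybenzyl)oxy]-4-oxohex-2-enal | O=C/C=C\C(=O)C(O)COCc1ccc(OC)cc1 | intermediate (not isolated)
6 | 6-hydroxy-2-{[(4-methoxybenzyl)oxy]methyl}-2H-pyran-3(6H)-one (racemic, both anomers) | O=C1C=CC(O)OC1COCc2ccc(OC)cc2 | intermediate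
7 | 5-oxo-6-{[(4-methoxybenzyl)oxy]methyl}-5,6-dihydro-2H-pyran-2-yl 3,4,5-trifluorobenzoate (racemic, both anomers) | O=C1C=CC(OC(=O)c2cc(F)c(F)c(F)c2)OC1COCc3ccc(OC)cc3 | intermediate
8 | allyloxy(tert-butyl)dimethylsilane | C=CCO[Si](C)(C)C(C)(C)C | starting material
9 | (E)-tert-butyldimethyl(prop-1-en-1-yloxy)silane | C/C=C/O[Si](C)(C)C(C)(C)C | intermediate
10 | 2-{[(4-methoxybenzyl)oxy]methyl}pyrylium-3-olate (3-oxidopyrylium) | [O-]c1ccc[o+]c1COCc2ccc(OC)cc2 | intermediate (not isolated)
11 | (1R,5S,6S,7S)-6-[(tert-butyldimethylsilyl)oxy]-1-{[(4-methoxybenzyl)oxy]methyl}-7-methyl-8-oxabicyclo[3.2.1]oct-3-en-2-one (silyloxy endo, methyl exo) | O=C1C=C[C@@H]2O[C@@]1(COCc3ccc(OC)cc3)[C@@H](C)[C@@H]2O[Si](C)(C)C(C)(C)C | intermediate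
12 | 7-hydroxy-7-{[(4-methoxybenzyl)oxy]methyl}-6-methyl-5-[(tert-butyldimethylsilyl)oxy]cyclohept-3-en-1-one (1α-OH, 1β-CH2OPMB, 9β-OSi, 10α-CH3; C7=C8) | O=C1CC=C[C@@H](O[Si](C)(C)C(C)(C)C)[C@H](C)[C@@]1(O)COCc2ccc(OC)cc2 | intermediate (not isolated)
13 | 7-hydroxy-7-{[(4-methoxybenzyl)oxy]methyl}-6-methyl-5-[(tert-butyldimethylsilyl)oxy]cyclohept-2-en-1-one (1α-OH, 1β-CH2OPMB, 9β-OSi, 10α-CH3; C6=C7) | O=C1C=CC[C@@H](O[Si](C)(C)C(C)(C)C)[C@H](C)[C@@]1(O)COCc2ccc(OC)cc2 | intermediate
14 | 7-{[(4-methoxybenzyl)oxy]methyl}-6-methyl-5-[(tert-butyldimethylsilyl)oxy]-7-[(triethylsilyl)oxy]cyclohept-2-en-1-one (1α-OSiEt3) | O=C1C=CC[C@@H](O[Si](C)(C)C(C)(C)C)[C@H](C)[C@@]1(O[Si](CC)(CC)CC)COCc2ccc(OC)cc2 | intermediate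
15 | 7-{[(4-methoxybenzyl)oxy]methyl}-6-methyl-5-[(tert-butyldimethylsilyl)oxy]-7-[(triethylsilyl)oxy]cyclohept-2-en-1-ol (5α-OH, cis to the C1 oxygen) | O[C@@H]1C=CC[C@@H](O[Si](C)(C)C(C)(C)C)[C@H](C)[C@@]1(O[Si](CC)(CC)CC)COCc2ccc(OC)cc2 | intermediate
16 | acetic anhydride | CC(=O)OC(C)=O | starting material
17 | acetate of 15 (5α-OAc) | CC(=O)O[C@@H]1C=CC[C@@H](O[Si](C)(C)C(C)(C)C)[C@H](C)[C@@]1(O[Si](CC)(CC)CC)COCc2ccc(OC)cc2 | intermediate
18 | 1-(trimethylsilyloxy)vinyl ether of 15 (O-silyl ketene acetal) | C=C(O[Si](C)(C)C)O[C@@H]1C=CC[C@@H](O[Si](C)(C)C(C)(C)C)[C@H](C)[C@@]1(O[Si](CC)(CC)CC)COCc2ccc(OC)cc2 | intermediate (not isolated)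
19 | trimethylsilyl ester of 20 | C[Si](C)(C)OC(=O)C[C@@H]1C[C@@H](O[Si](C)(C)C(C)(C)C)[C@H](C)[C@@](O[Si](CC)(CC)CC)(COCc2ccc(OC)cc2)C=C1 | intermediate (not isolated)
20 | 2-[4-{[(4-methoxybenzyl)oxy]methyl}-5-methyl-6-[(tert-butyldimethylsilyl)oxy]-4-[(triethylsilyl)oxy]cyclohept-2-en-1-yl]acetic acid (7α-CH2CO2H; C5=C6) | OC(=O)C[C@@H]1C[C@@H](O[Si](C)(C)C(C)(C)C)[C@H](C)[C@@](O[Si](CC)(CC)CC)(COCc2ccc(OC)cc2)C=C1 | intermediate
21 | 2-[4-(hydroxymethyl)-5-methyl-6-[(tert-butyldimethylsilyl)oxy]-4-[(triethylsilyl)oxy]cyclohept-2-en-1-yl]acetic acid (1β-CH2OH) | OC(=O)C[C@@H]1C[C@@H](O[Si](C)(C)C(C)(C)C)[C@H](C)[C@@](O[Si](CC)(CC)CC)(CO)C=C1 | intermediate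
22 | 5β,6β-epoxide of 21 | OC(=O)C[C@@H]1C[C@@H](O[Si](C)(C)C(C)(C)C)[C@H](C)[C@@](O[Si](CC)(CC)CC)(CO)[C@H]2O[C@@H]12 | intermediate (not isolated)
23 | 8-hydroxy-7-(hydroxymethyl)-6-methyl-5-[(tert-butyldimethylsilyl)oxy]-7-[(triethylsilyl)oxy]octahydro-2H-cyclohepta[b]furan-2-one (6α-O/7α-C cis-lactone, 5β-OH, 1α-OSiEt3, 9β-OSi, 10α-CH3) | C1C(=O)O[C@@H]2[C@H]1C[C@@H](O[Si](C)(C)C(C)(C)C)[C@H](C)[C@@](O[Si](CC)(CC)CC)(CO)[C@H]2O | intermediate
24 | N,N-dimethylmethyleneiminium iodide | C=[N+](C)C.[I-] | starting material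
25 | 3-[(dimethylamino)methyl] derivative of 23 (C11 epimers) | CN(C)CC1C(=O)O[C@@H]2[C@H]1C[C@@H](O[Si](C)(C)C(C)(C)C)[C@H](C)[C@@](O[Si](CC)(CC)CC)(CO)[C@H]2O | intermediate (not isolated)
26 | 3-[(trimethylammonio)methyl] iodide derived from 25 | C[N+](C)(C)CC1C(=O)O[C@@H]2[C@H]1C[C@@H](O[Si](C)(C)C(C)(C)C)[C@H](C)[C@@](O[Si](CC)(CC)CC)(CO)[C@H]2O.[I-] | intermediate (not isolated)
27 | 8-hydroxy-7-(hydroxymethyl)-6-methyl-3-methylidene-5-[(tert-butyldimethylsilyl)oxy]-7-[(triethylsilyl)oxy]octahydro-2H-cyclohepta[b]furan-2-one | C=C1C(=O)O[C@@H]2[C@H]1C[C@@H](O[Si](C)(C)C(C)(C)C)[C@H](C)[C@@](O[Si](CC)(CC)CC)(CO)[C@H]2O | intermediate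
28 | 8-hydroxy-6-methyl-3-methylidene-2-oxo-5-[(tert-butyldimethylsilyl)oxy]-7-[(triethylsilyl)oxy]octahydro-2H-cyclohepta[b]furan-7-carbaldehyde | C=C1C(=O)O[C@@H]2[C@H]1C[C@@H](O[Si](C)(C)C(C)(C)C)[C@H](C)[C@@](O[Si](CC)(CC)CC)(C=O)[C@H]2O | intermediate
29 | isovaleryl chloride (3-methylbutanoyl chloride) | CC(C)CC(=O)Cl | starting material
30 | 7-formyl-6-methyl-3-methylidene-2-oxo-5-[(tert-butyldimethylsilyl)oxy]-7-[(triethylsilyl)oxy]octahydro-2H-cyclohepta[b]furan-8-yl 3-methylbutanoate (5β-ester) | C=C1C(=O)O[C@@H]2[C@H]1C[C@@H](O[Si](C)(C)C(C)(C)C)[C@H](C)[C@@](O[Si](CC)(CC)CC)(C=O)[C@H]2OC(=O)CC(C)C | intermediate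
31 | (E)-1-bromoprop-1-ene | C/C=C/Br | starting material
32 | (E)-prop-1-enylchromium dichloride | C/C=C/[Cr](Cl)Cl | intermediate (not isolated)
33 | 7-[(E)-1-hydroxybut-2-enyl]-6-methyl-3-methylidene-2-oxo-5-[(tert-butyldimethylsilyl)oxy]-7-[(triethylsilyl)oxy]octahydro-2H-cyclohepta[b]furan-8-yl 3-methylbutanoate (C2 epimers) | C=C1C(=O)O[C@@H]2[C@H]1C[C@@H](O[Si](C)(C)C(C)(C)C)[C@H](C)[C@@](O[Si](CC)(CC)CC)(C(O)/C=C/C)[C@H]2OC(=O)CC(C)C | intermediate
34 | 7-[(E)-but-2-enoyl]-6-methyl-3-methylidene-2-oxo-5-[(tert-butyldimethylsilyl)oxy]-7-[(triethylsilyl)oxy]octahydro-2H-cyclohepta[b]furan-8-yl 3-methylbutanoate | C=C1C(=O)O[C@@H]2[C@H]1C[C@@H](O[Si](C)(C)C(C)(C)C)[C@H](C)[C@@](O[Si](CC)(CC)CC)(C(=O)/C=C/C)[C@H]2OC(=O)CC(C)C | intermediate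
35 | 7-[(E)-but-2-enoyl]-5,7-dihydroxy-6-methyl-3-methylidene-2-oxooctahydro-2H-cyclohepta[b]furan-8-yl 3-methylbutanoate (1α-OH, 5β-ester, 6α-O/7α-C cis-lactone, 9β-OH, 10α-CH3) | C=C1C(=O)O[C@@H]2[C@H]1C[C@@H](O)[C@H](C)[C@@](O)(C(=O)/C=C/C)[C@H]2OC(=O)CC(C)C | target

Total step count: 18. Longest linear sequence: 17 steps (steps 1–3 and 5–18, from furan); step 4 is a one-step branch that joins at step 5.

Steps most likely to fail

1. Step 5. The β-methylated silyl enol ether may add too slowly, so that the ylide dimerises. The 2-substituted pyranone may condense poorly with the amine catalyst. Facial discrimination may also be insufficient. The fallback gives up catalyst control and sets out from 7 and 9. The ylide 10 is generated with an achiral base (i-Pr2NEt, MeCN, rt to 60 °C, 9 in excess), the known base-mediated oxidopyrylium cycloaddition. This should give 11 together with its mirror image, (1S,5R,6R,7R)-6-[(tert-butyldimethylsilyl)oxy]-1-{[(4-methoxybenzyl)oxy]methyl}-7-methyl-8-oxabicyclo[3.2.1]oct-3-en-2-one F1. The two are separated by preparative chromatography on a chiral stationary phase (amylose tris(3,5-dimethylphenylcarbamate)), and the route is rejoined at 11.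

2. Step 6. Electron transfer may break the other bond of the bridge (C1–O, which is α to the ketone) instead of C8–O, or the enone may be over-reduced. The fallback replaces electron transfer by a polar addition and an organozinc elimination, and sets out from 11. Conjugate addition of iodide (Me3SiI, CH2Cl2, −78 °C) gives the β-iodo silyl enol ether F2, with iodine at C7 on the α-face. Aqueous work-up gives the β-iodo ketone F3. Zinc dust (EtOH, aq. NH4Cl, rt) inserts into the C7–I bond, and the organozinc can only expel the vicinal C8–O bond (Boord-type fragmentation). This gives the deconjugated enone 12, where the route is rejoined before the base isomerisation of step 6.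

3. Step 8. Hydride may be delivered to the α-face if Felkin–Anh control is weak, giving the C5 epimer, which would carry the side chain to the wrong face of C7. The fallback uses intramolecular hydride delivery and sets out from 14. DDQ (CH2Cl2–pH 7 buffer) frees the hydroxymethyl group to give the primary alcohol 7-(hydroxymethyl)-6-methyl-5-[(tert-butyldimethylsilyl)oxy]-7-[(triethylsilyl)oxy]cyclohept-2-en-1-one F4. Me4NBH(OAc)3 (MeCN–AcOH, −30 °C) then transfers hydride from the boron bound to that β-face oxygen (hydroxyl-directed reduction), which can only reach the β-face of C5 and gives the diol F5 with the C5 hydroxyl α. Bu2SnO (toluene, reflux) forms the dibutylstannylene acetal F6 of the 1,3-diol, and PMBCl with CsF in DMF alkylates its primary oxygen, which returns the route to 15.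

Further compounds
F1 | step 5 | (1S,5R,6R,7R)-6-[(tert-butyldimethylsilyl)oxy]-1-{[(4-methoxybenzyl)oxy]methyl}-7-methyl-8-oxabicyclo[3.2.1]oct-3-en-2-one (enantiomer of 11) | O=C1C=C[C@H]2O[C@]1(COCc3ccc(OC)cc3)[C@H](C)[C@H]2O[Si](C)(C)C(C)(C)C
F2 | step 6 | trimethylsilyl enol ether of F3: 6-[(tert-butyldimethylsilyl)oxy]-4-iodo-1-{[(4-methoxybenzyl)oxy]methyl}-7-methyl-2-(trimethylsilyloxy)-8-oxabicyclo[3.2.1]oct-2-ene (iodine syn to the bridge oxygen) | C[Si](C)(C)OC1=C[C@H](I)[C@@H]2O[C@@]1(COCc3ccc(OC)cc3)[C@@H](C)[C@@H]2O[Si](C)(C)C(C)(C)C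
F3 | step 6 | 6-[(tert-butyldimethylsilyl)oxy]-4-iodo-1-{[(4-methoxybenzyl)oxy]methyl}-7-methyl-8-oxabicyclo[3.2.1]octan-2-one (iodine at C7 of the target numbering, syn to the bridge oxygen) | O=C1C[C@H](I)[C@@H]2O[C@@]1(COCc3ccc(OC)cc3)[C@@H](C)[C@@H]2O[Si](C)(C)C(C)(C)C
F4 | step 8 | 7-(hydroxymethyl)-6-methyl-5-[(tert-butyldimethylsilyl)oxy]-7-[(triethylsilyl)oxy]cyclohept-2-en-1-one (1β-CH2OH, 1α-OSiEt3) | O=C1C=CC[C@@H](O[Si](C)(C)C(C)(C)C)[C@H](C)[C@@]1(O[Si](CC)(CC)CC)CO
F5 | step 8 | 7-(hydroxymethyl)-6-methyl-5-[(tert-butyldimethylsilyl)oxy]-7-[(triethylsilyl)oxy]cyclohept-2-en-1-ol (5α-OH) | O[C@@H]1C=CC[C@@H](O[Si](C)(C)C(C)(C)C)[C@H](C)[C@@]1(O[Si](CC)(CC)CC)CO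
F6 | step 8 | dibutylstannylene acetal of F5 (2,2-dibutyl-1,3,2-dioxastanninane spanning the C5 oxygen and the CH2O group) | CCCC[Sn]3(CCCC)O[C@@H]1C=CC[C@@H](O[Si](C)(C)C(C)(C)C)[C@H](C)[C@@]1(O[Si](CC)(CC)CC)CO3
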